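**Plan**

1. Retrosynthesis: the two benzyl ethers and a carboxyl group on ring A are put back. Ring A is then cut at C1–C6 (C1 carries the chain, C6 is the CH between C1 and the hydroxyl carbon C5), which unrolls it into an acyclic 3,5,7-triketo ester. That chain is cut at its C6–C7 bond into a 15-arylpentadecanoate and methyl 3,5-dioxohexanoate, and finally at the aryl–CH2 bond of ring B.
2. Enabling feature: in ring A the chain carbon C1, the methoxy carbon C3 and the hydroxyl carbon C5 alternate around the ring, which is the imprint of the C7, C5 and C3 carbonyls of a tetraketide. Ring A is therefore a decarboxylated 6-alkyl-2,4-dihydroxybenzoate, in which only the hydroxyl beside the ester is chelated, so a single oxygen can be methylated.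
3. Forward: ring B is bought as its bis-benzyl ether. The C15 chain from pentadecalactone is coupled to it, lengthened by six carbons with the diketo ester trianion, and ring A is closed last by aldol aromatisation. Methylation, loss of the ester as CO2 and hydrogenolysis finish the route.
4. Stereochemistry: none to set; the target has no stereocentre and no double-bond geometry.

Key step: step 5

Remark: methyl 3,5-dioxohexanoate is taken as a purchasable reagent; the target is achiral, so the SMILES strings carry no stereodescriptors.

**Route**

Step 1
Reactants: 1 pentadecalactone (oxacyclohexadecan-2-one)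
Product: 2 15-bromopentadecanoic acid
Conditions: HBr (33% in AcOH), cat. H2SO4, 100 °C
Reagents that add atoms: hydrogen bromide, Br
Why: Acid-mediated opening of the macrolactone followed by SN2 displacement at the primary carbinol carbon by bromide is the standard lactone to ω-bromo acid conversion and leaves the carboxyl group untouched.

Step 2
Reactants: 2 15-bromopentadecanoic acid
Product: 3 methyl 15-bromopentadecanoate
Conditions: MeOH, cat. H2SO4, reflux
Reagents that add atoms: methanol, CO
Why: Fischer esterification of an unhindered acid in excess methanol should go to completion, and the primary bromide is inert to acidic methanol.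

Step 3
Reactants: 3 methyl 15-bromopentadecanoate; 4 1-bromo-3,5-bis(benzyloxy)benzene
Product: 6 methyl 15-[3,5-bis(benzyloxy)phenyl]pentadecanoate, via aryl Grignard reagent 5 (not isolated)
Conditions: 4, Mg, cat. I2, THF, reflux; then added slowly to 3, Li2CuCl4 (3 mol%), THF–NMP, −10 to 0 °C
Reagents that add atoms: none
Why: In this Kochi-type copper-catalysed cross-coupling the arylcuprate formed from Li2CuCl4 should displace the primary bromide much faster than the Grignard reagent adds to the methyl ester at low temperature, and the benzyl ethers are inert to both organometallics.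

Step 4
Reactants: 6 methyl 15-[3,5-bis(benzyloxy)phenyl]pentadecanoate; 7 methyl 3,5-dioxohexanoate
Product: 9 methyl 21-[3,5-bis(benzyloxy)phenyl]-3,5,7-trioxohenicosanoate, via trilithium trianion 8 (not isolated)
Conditions: 7 (2.2 equiv), LiN(iPr)2 (6.6 equiv), THF, 0 °C; then 6, 0 °C to rt; aq. HCl quench
Reagents that add atoms: none
Why: This is a Claisen-type C-acylation of a β-dicarbonyl polyanion, in which the terminal C6 carbanion of 8 (the last formed and most nucleophilic site) should attack the ester carbonyl of 6, while the second equivalent of trianion takes up the acidic protons of the triketo ester as it forms.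

Step 5
Reactants: 9 methyl 21-[3,5-bis(benzyloxy)phenyl]-3,5,7-trioxohenicosanoate
Product: 11 methyl 2-{14-[3,5-bis(benzyloxy)phenyl]tetradecyl}-4,6-dihydroxybenzoate, via aldol adduct 10 (not isolated)
Conditions: Cs2CO3, MeOH, rt; then HCl in MeOH, rt
Reagents that add atoms: none
Why: Carbonate converts 9 into its enolates and the C2 carbon, acidified by the ester and the C3 ketone, adds to the C7 ketone to give aldol adduct 10, which loses water and tautomerises at C3 and C5 to the benzene ring, an irreversible exit that drains the reversible aldol equilibrium. The closest known reaction type is the base-mediated aldol aromatisation of 3,5,7-triketo esters to β-resorcylates, the flask version of alkylresorcylic acid formation by polyketide synthases. Ring A closes in a 6-(enolendo)-exo-trig mode through the new bond between chain atoms C2 and C7, which are C6 and C1 of ring A once the carboxyl group is gone. No stereocentre has to be controlled, because the carbinol carbon of 10 becomes aromatic. The selectivity needed is aldol closure in preference to Claisen closure of C6 onto the ester (an acylphloroglucinol) and to lactonisation (a pyrone); the substrate helps because C7 is a ketone while C1 is only a methyl ester, the caesium base in methanol avoids the magnesium chelation that templates the Claisen mode, and the cold methanolic HCl finish completes dehydration without the hot anhydrous acid that favours pyrones. The benzyl ethers and ring B take no part.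

Step 6
Reactants: 11 methyl 2-{14-[3,5-bis(benzyloxy)phenyl]tetradecyl}-4,6-dihydroxybenzoate
Product: 12 methyl 2-{14-[3,5-bis(benzyloxy)phenyl]tetradecyl}-6-hydroxy-4-methoxybenzoate
Conditions: MeI (1.1 equiv), K2CO3, acetone, rt to 40 °C
Reagents that add atoms: iodomethane, CI
Why: In this Williamson O-methylation the 4-hydroxyl para to the ester is free and the more acidic, whereas the 6-hydroxyl is hydrogen-bonded to the ester carbonyl and should stay unalkylated with one equivalent of MeI and a weak base, so exactly one methyl ether should form.

Step 7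
Reactants: 12 methyl 2-{14-[3,5-bis(benzyloxy)phenyl]tetradecyl}-6-hydroxy-4-methoxybenzoate
Product: 14 3-{14-[3,5-bis(benzyloxy)phenyl]tetradecyl}-5-methoxyphenol, via free salicylic acid 13 (not isolated)
Conditions: KOH, DMSO–H2O, 100 °C; then aq. H2SO4 to pH 1, 90 °C
Reagents that add atoms: none
Why: Hydroxide in aqueous DMSO should saponify the hindered salicylate, and on acidification the electron-rich 2-hydroxy-4-methoxybenzoic acid 13 should undergo protodecarboxylation through ipso protonation, as β-resorcylic acids do on warming, while the benzyl and methyl ethers are stable to both stages.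

Step 8
Reactants: 14 3-{14-[3,5-bis(benzyloxy)phenyl]tetradecyl}-5-methoxyphenol
Product: 15 5-[14-(3-hydroxy-5-methoxyphenyl)tetradecyl]benzene-1,3-diol (CID16109872)
Conditions: H2 (1 atm), 10% Pd/C, EtOAc–MeOH, rt
Reagents that add atoms: none
Why: Catalytic hydrogenolysis should cleave both benzyl aryl ethers cleanly, since 14 contains no other group that is reducible under these conditions.

**Compound list**

1 | pentadecalactone (oxacyclohexadecan-2-one) | O=C1CCCCCCCCCCCCCCO1 | starting material
2 | 15-bromopentadecanoic acid | OC(=O)CCCCCCCCCCCCCCBr | intermediate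
3 | methyl 15-bromopentadecanoate | COC(=O)CCCCCCCCCCCCCCBr | intermediate
4 | 1-bromo-3,5-bis(benzyloxy)benzene | Brc1cc(OCc2ccccc2)cc(OCc2ccccc2)c1 | starting material
5 | [3,5-bis(benzyloxy)phenyl]magnesium bromide (formed in the flask) | Br[Mg]c1cc(OCc2ccccc2)cc(OCc2ccccc2)c1 | intermediate
6 | methyl 15-[3,5-bis(benzyloxy)phenyl]pentadecanoate | COC(=O)CCCCCCCCCCCCCCc1cc(OCc2ccccc2)cc(OCc2ccccc2)c1 | intermediate
7 | methyl 3,5-dioxohexanoate | COC(=O)CC(=O)CC(C)=O | starting material
8 | trilithium salt of the 2,4,6-trianion of methyl 3,5-dioxohexanoate (formed in the flask) | [Li+].[Li+].[Li+].COC(=O)[CH-]C(=O)[CH-]C(=O)[CH2-] | intermediate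
9 | methyl 21-[3,5-bis(benzyloxy)phenyl]-3,5,7-trioxohenicosanoate | COC(=O)CC(=O)CC(=O)CC(=O)CCCCCCCCCCCCCCc1cc(OCc2ccccc2)cc(OCc2ccccc2)c1 | intermediate
10 | methyl 2-{14-[3,5-bis(benzyloxy)phenyl]tetradecyl}-2-hydroxy-4,6-dioxocyclohexane-1-carboxylate (aldol adduct, formed in the flask) | COC(=O)C1C(=O)CC(=O)CC1(O)CCCCCCCCCCCCCCc1cc(OCc2ccccc2)cc(OCc2ccccc2)c1 | intermediate
11 | methyl 2-{14-[3,5-bis(benzyloxy)phenyl]tetradecyl}-4,6-dihydroxybenzoate | COC(=O)c1c(O)cc(O)cc1CCCCCCCCCCCCCCc1cc(OCc2ccccc2)cc(OCc2ccccc2)c1 | intermediate
12 | methyl 2-{14-[3,5-bis(benzyloxy)phenyl]tetradecyl}-6-hydroxy-4-methoxybenzoate | COC(=O)c1c(O)cc(OC)cc1CCCCCCCCCCCCCCc1cc(OCc2ccccc2)cc(OCc2ccccc2)c1 | intermediate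
13 | 2-{14-[3,5-bis(benzyloxy)phenyl]tetradecyl}-6-hydroxy-4-methoxybenzoic acid (formed in the flask) | OC(=O)c1c(O)cc(OC)cc1CCCCCCCCCCCCCCc1cc(OCc2ccccc2)cc(OCc2ccccc2)c1 | intermediate
14 | 3-{14-[3,5-bis(benzyloxy)phenyl]tetradecyl}-5-methoxyphenol | COc1cc(O)cc(CCCCCCCCCCCCCCc2cc(OCc3ccccc3)cc(OCc3ccccc3)c2)c1 | intermediate
15 | 5-[14-(3-hydroxy-5-methoxyphenyl)tetradecyl]benzene-1,3-diol (CID16109872) | COc1cc(O)cc(CCCCCCCCCCCCCCc2cc(O)cc(O)c2)c1 | target

**Count**

Total steps: 8. Longest linear sequence: 8 steps (1 to 15); the coupling partners 4 and 7 are purchased.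

**Steps most likely to fail**

Step 4. Proton transfer from the forming, strongly acidic triketo ester (or from the α-methylene of 6) to unreacted trianion could stall the acylation, and self-condensation of 6 could intrude. The fallback sets out from ester 6 and comes back at triketo ester 9. Ester 6 would be treated with MeNHOMe·HCl and iPrMgCl in THF at −20 °C to give the Weinreb amide N-methoxy-N-methyl-15-[3,5-bis(benzyloxy)phenyl]pentadecanamide F1. Trianion 8 should add to F1 to form a chelated tetrahedral adduct that holds until the acidic quench, so no acidic triketone is released while carbanion is still present, and work-up should deliver 9.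

Step 5. Ring closure could take the wrong course, by Claisen attack on the ester, by lactonisation to a pyrone, or by retro-Claisen cleavage of the polyketone. The fallback sets out from ester 6 and comes back at resorcylate 11, bypassing 9. The Weinreb amide F1 described above would acylate the dianion (LiN(iPr)2, THF, −78 °C) of 2,2-dimethyl-6-(2-oxopropyl)-4H-1,3-dioxin-4-one F2, itself prepared from commercial 2,2,6-trimethyl-4H-1,3-dioxin-4-one with LiN(SiMe3)2 and acetyl chloride. The product would be 6-{18-[3,5-bis(benzyloxy)phenyl]-2,4-dioxooctadecyl}-2,2-dimethyl-4H-1,3-dioxin-4-one F3. In F3 the carboxyl carbon is locked in the dioxinone ring on the far side of the double bond from the side chain, so Claisen closure is geometrically out of reach. Et3N in CH2Cl2 should then close the same ring bond (dioxinone C5 onto the terminal ketone) to give 5-{14-[3,5-bis(benzyloxy)phenyl]tetradecyl}-7-hydroxy-2,2-dimethyl-4H-1,3-benzodioxin-4-one F4. NaOMe in MeOH would open the acetonide of F4 to the methyl ester 11.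

Step 3. Homocoupling of the aryl Grignard reagent, its addition to the ester, or reduction and elimination at the bromide could erode the coupling. The fallback sets out from bromo ester 3 and comes back at ester 6. Zn dust with LiCl in THF at 50 °C should insert into the C–Br bond of 3 to give the ester-tolerant (15-methoxy-15-oxopentadecyl)zinc bromide F5. Negishi coupling of F5 with aryl bromide 4 under Pd(OAc)2 and SPhos in THF should then give 6.

**Further compounds**

F1 | step 4 | N-methoxy-N-methyl-15-[3,5-bis(benzyloxy)phenyl]pentadecanamide | CON(C)C(=O)CCCCCCCCCCCCCCc1cc(OCc2ccccc2)cc(OCc2ccccc2)c1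
F2 | step 5 | 2,2-dimethyl-6-(2-oxopropyl)-4H-1,3-dioxin-4-one | CC(=O)CC1=CC(=O)OC(C)(C)O1
F3 | step 5 | 6-{18-[3,5-bis(benzyloxy)phenyl]-2,4-dioxooctadecyl}-2,2-dimethyl-4H-1,3-dioxin-4-one | CC1(C)OC(=O)C=C(CC(=O)CC(=O)CCCCCCCCCCCCCCc2cc(OCc3ccccc3)cc(OCc3ccccc3)c2)O1
F4 | step 5 | 5-{14-[3,5-bis(benzyloxy)phenyl]tetradecyl}-7-hydroxy-2,2-dimethyl-4H-1,3-benzodioxin-4-one | CC1(C)OC(=O)c2c(CCCCCCCCCCCCCCc3cc(OCc4ccccc4)cc(OCc4ccccc4)c3)cc(O)cc2O1
F5 | step 3 | (15-methoxy-15-oxopentadecyl)zinc bromide | COC(=O)CCCCCCCCCCCCCC[Zn]Br
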